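Ring C is disconnected at O1–C2 and C3–C4. O1, C8a, C4a and C4 are read as the four-atom oxadiene of an ortho-quinone methide built on ring A, and C2–C3 as the vinyl group of a dimethoxystyrene. One chiral-acid-controlled inverse-demand oxa-Diels–Alder reaction between the ring-A salicylaldehyde (activated in the flask by an orthoformate) and the styrene closes the pyran ring, forms both skeletal bonds and sets C2. It gives a 4-methoxyflavan in which C4 is already oxygenated. The precursor is a simple ortho-formylated phenol made in one step. A single oxidative cleavage of the C4 methyl ether then unveils the flavanone carbonyl.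

Key step: step 2

Assumption: the sense of induction of the chiral acid cannot be assigned in advance, so the enantiomer of the catalyst is chosen such that the (2S) series is formed; atom labels follow flavanone numbering (O1, C2 to C8a).

Step 1
Reactants: 1 3,4,5-trimethoxyphenol
Product: 3 2-hydroxy-4,5,6-trimethoxybenzaldehyde, via salicyl alcohol 2 (not isolated)
Conditions: MgCl2, Et3N, (CH2O)n, MeCN, reflux; then 1 M HCl
Reagents that add atoms: paraformaldehyde (formaldehyde source), C=O
Why: In this Casnati–Skattebøl ortho-formylation the phenoxide ArOMgCl delivers formaldehyde to the carbon ortho to the hydroxyl (both ortho positions are equivalent, the para position is blocked), and a second formaldehyde oxidises the salicyl alcohol 2 to the aldehyde by hydride transfer.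

Step 2
Reactants: 3 2-hydroxy-4,5,6-trimethoxybenzaldehyde, 4 trimethyl orthoformate, 5 3,4-dimethoxystyrene
Product: 8 (2S,4S)-2-(3,4-dimethoxyphenyl)-4,5,6,7-tetramethoxychromane, via dimethyl acetal 6 (not isolated), via ortho-quinone methide 7 (not isolated)
Conditions: 3 + 4 (1.5 equiv), 3,3'-bis(2,4,6-triisopropylphenyl)-1,1'-binaphthyl-2,2'-diyl N-triflylphosphoramide (10 mol %, the enantiomer that gives the (2S) product), 5 Å MS, PhMe, rt; then −40 °C, 5 (1.5 equiv) added slowly; Et3N quench
Reagents that add atoms: none
Why: Proposed new method: the acid turns 3 and 4 into acetal 6, which loses methanol to give the O-protonated 4-methoxy ortho-quinone methide 7 as a hydrogen-bonded contact ion pair with the chiral phosphoramidate, and the electron-rich alkene 5 then adds across O1=C8a–C4a=C4 in an asynchronous inverse-electron-demand oxa-Diels–Alder reaction (C3–C4 bond leading, O1–C2 bond following) that restores the aromaticity of ring A. The closest known reaction types are the achiral acid-promoted three-component synthesis of 2-aryl-4-alkoxychromans from salicylaldehydes, orthoformates and styrenes and the chiral phosphoric-acid-type [4+2] cycloadditions of ortho-quinone methides generated from ortho-hydroxybenzyl alcohols; what is new is chiral-anion control over an alkoxy-substituted methide reacting with a styrene that offers no hydrogen-bonding handle. The pyran ring is closed by intermolecular [4+2] cycloaddition, which in the stepwise limit is a 6-exo-trig capture of the benzylic cation by the phenol oxygen. C2 is set by the face of the oxadiene left open by the anion together with the endo orientation of the aryl group, and C4 additionally by the E geometry of the methide (methoxy outside), which leads to the 2,4-cis isomer; since C4 is erased in step 3, a C4 epimer with the same C2 configuration would serve equally. The step needs regioselectivity and enantioselectivity at C2: the 3,4-dimethoxyphenyl group localises the developing positive charge on the benzylic carbon so that only the CH2 terminus bonds to C4, and the free phenol OH of 7 is the anchor that ties the methide to the chiral anion.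

Step 3
Reactants: 8 (2S,4S)-2-(3,4-dimethoxyphenyl)-4,5,6,7-tetramethoxychromane
Product: 10 (2S)-2-(3,4-dimethoxyphenyl)-5,6,7-trimethoxychroman-4-one, via hemiketal 9 (not isolated)
Conditions: DDQ (1.2 equiv), CH2Cl2/pH 7 aqueous phosphate buffer (10:1), 0 °C to rt
Reagents that add atoms: water, O
Why: DDQ removes hydride from C4–H, which is benzylic to the tetra-oxygenated ring A and alpha to the methoxy group (oxidative benzylic ether cleavage, the reaction type of PMB and DMB ether removal), water traps the oxocarbenium ion as hemiketal 9 and this expels methanol to give the ketone, whose carbonyl group deactivates ring A against further oxidation, while the neutral buffered medium leaves C2 untouched because no base is present to open the flavanone to the chalcone.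

Compound list
1 | 3,4,5-trimethoxyphenol | COc1cc(O)cc(OC)c1OC | starting material
2 | 2-(hydroxymethyl)-3,4,5-trimethoxyphenol (salicyl alcohol, present as its ArOMgCl salt) | OCc1c(O)cc(OC)c(OC)c1OC | intermediate (not isolated)
3 | 2-hydroxy-4,5,6-trimethoxybenzaldehyde | O=Cc1c(O)cc(OC)c(OC)c1OC | intermediate
4 | trimethyl orthoformate | COC(OC)OC | starting material
5 | 3,4-dimethoxystyrene | C=Cc1ccc(OC)c(OC)c1 | starting material
6 | 2-(dimethoxymethyl)-3,4,5-trimethoxyphenol (dimethyl acetal of 3) | COC(OC)c1c(O)cc(OC)c(OC)c1OC | intermediate (not isolated)
7 | (6E)-3,4,5-trimethoxy-6-(methoxymethylidene)cyclohexa-2,4-dien-1-one (4-methoxy ortho-quinone methide, drawn neutral; it reacts as the O-protonated ion pair with the chiral anion) | CO/C=C1/C(=O)C=C(OC)C(OC)=C1OC | intermediate (not isolated)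
8 | (2S,4S)-2-(3,4-dimethoxyphenyl)-4,5,6,7-tetramethoxychromane (2,4-cis) | COc1ccc([C@@H]2C[C@H](OC)c3c(cc(OC)c(OC)c3OC)O2)cc1OC | intermediate
9 | (2S)-2-(3,4-dimethoxyphenyl)-4,5,6,7-tetramethoxychroman-4-ol (hemiketal; C4 configuration immaterial, left undefined) | COc1ccc([C@@H]2CC(O)(OC)c3c(cc(OC)c(OC)c3OC)O2)cc1OC | intermediate (not isolated)
10 | (2S)-2-(3,4-dimethoxyphenyl)-5,6,7-trimethoxychroman-4-one, i.e. (2S)-5,6,7,3',4'-pentamethoxyflavanone | COc1ccc([C@@H]2CC(=O)c3c(cc(OC)c(OC)c3OC)O2)cc1OC | target

Total step count: 3. Longest linear sequence: 3 steps (1 to 3 to 8 to 10).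

Steps most likely to fail

Step 2 (new method). Several processes could defeat it:
- weak facial or endo/exo discrimination by the chiral ion pair, which lowers the enantiomeric purity at C2;
- erosion of C2 by reversible acid-mediated ionisation of the O1–C2 bond in the product;
- cationic oligomerisation of the styrene;
- Friedel–Crafts attack of the electron-rich C8 position of the product on the methide;
- capture of the benzylic cation by methanol before ring closure.

Because C4 is erased later, the enantiomeric purity at C2 would be judged on 10 after oxidation. If the cis and trans adducts turned out to carry opposite C2 configurations, they would be separated before step 3.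

The fallback uses known chemistry, sets out from 1 and rejoins the route at 10. C-Acetylation of 1 (Ac2O, BF3·OEt2, Friedel–Crafts/Fries type) should give 1-(6-hydroxy-2,3,4-trimethoxyphenyl)ethan-1-one F1. Condensation with N,N-dimethylformamide dimethyl acetal should give the enaminone (E)-3-(dimethylamino)-1-(6-hydroxy-2,3,4-trimethoxyphenyl)prop-2-en-1-one F2. Acid (HCl, CH2Cl2) should cyclise it to 5,6,7-trimethoxy-4H-chromen-4-one F3. Asymmetric conjugate addition of 3,4-dimethoxyphenylboronic acid to F3 would then give 10 directly. The catalyst would be Pd(OCOCF3)2 (divalent palladium) with the chiral pyridine-oxazoline ligand 4-tert-butyl-2-(pyridin-2-yl)-4,5-dihydrooxazole (enantiomer chosen to give 2S), with NH4PF6 and H2O in ClCH2CH2Cl at 60 °C.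

Step 3. Possible failures are competing hydride abstraction at C2–H (loss of the stereocentre or ring opening), slow oxidation if C4–H is poorly aligned with the ring-A π system, loss of H3 to an enol ether that is oxidised further, and over-oxidation toward the flavone.

The fallback sets out from 8 and rejoins at 10. Exchange of the 4-methoxy group for hydroxyl by SN1 solvolysis in dilute aqueous acid (pyridinium p-toluenesulfonate, THF/H2O, rt) should give (2S)-2-(3,4-dimethoxyphenyl)-5,6,7-trimethoxychroman-4-ol F4 as its C4 epimers. Oxidation of this benzylic alcohol with activated MnO2 in CH2Cl2 (or Dess–Martin periodinane with NaHCO3) would then give 10 under non-basic conditions.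

Step 1. The very electron-rich ring may over-react (second formylation at the remaining ortho position, or condensation of the salicyl alcohol stage with unreacted phenol to diarylmethanes), or the reaction may stall before the hydride-transfer oxidation.

The fallback sets out from 1 and rejoins at 3. Protection with MOMCl and i-Pr2NEt should give 1,2,3-trimethoxy-5-(methoxymethoxy)benzene F5. Directed ortho-lithiation (n-BuLi, THF, 0 °C; the two ortho sites are equivalent and each is flanked by OMOM and OMe) followed by a DMF quench should give 2,3,4-trimethoxy-6-(methoxymethoxy)benzaldehyde F6. Aqueous HCl in THF would remove the MOM group to give 3.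

Further compounds
F1 | step 2 | 1-(6-hydroxy-2,3,4-trimethoxyphenyl)ethan-1-one | CC(=O)c1c(O)cc(OC)c(OC)c1OC
F2 | step 2 | (E)-3-(dimethylamino)-1-(6-hydroxy-2,3,4-trimethoxyphenyl)prop-2-en-1-one | CN(C)/C=C/C(=O)c1c(O)cc(OC)c(OC)c1OC
F3 | step 2 | 5,6,7-trimethoxy-4H-chromen-4-one | O=c1ccoc2cc(OC)c(OC)c(OC)c12
F4 | step 3 | (2S)-2-(3,4-dimethoxyphenyl)-5,6,7-trimethoxychroman-4-ol (both C4 epimers; C4 left undefined) | COc1ccc([C@@H]2CC(O)c3c(cc(OC)c(OC)c3OC)O2)cc1OC
F5 | step 1 | 1,2,3-trimethoxy-5-(methoxymethoxy)benzene | COCOc1cc(OC)c(OC)c(OC)c1
F6 | step 1 | 2,3,4-trimethoxy-6-(methoxymethoxy)benzaldehyde | COCOc1cc(OC)c(OC)c(OC)c1C=O
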